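Ring B of the target holds a β-hydroxy ketone, C1(=O)–C2H2–C3(OH)Ph, beside the C4 stereocentre. Taking away C2 and the C3 oxygen in thought leaves a 2-phenylindanone whose five-membered ring is C1, C3, C4, C4a, C8a; the route builds that indanone, bridges C1 and C3 with C2 as a cyclopropanol, and then lets Mn(acac)2/O2 break the C1–C3 bond. This single operation enlarges the ring to ring B, forms the C3–O bond and sets C3 anti to the C4 pyranonyl group. The precursor is the bis-benzyl-protected, 6a-phenyl, 6-pyranonyl cyclopropa[a]inden-1a-ol 17, whose C6 centre (future C4) comes from an asymmetric conjugate addition to a 2-phenylindenone.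

Key step: step 10

Assumption: the target stereoisomer is (3S,4S), that is, C3–OH trans to the C4 pyranonyl group and C3–Ph cis to it.
Assumption: the catalyst from [RhCl(C2H4)2]2 and the chiral diene is taken to show the same facial preference on indenone 5 as on simple cyclic enones, which points to the (S,S)-diene; if the opposite sense is found, the (R,R)-diene is used with no other change.

Step 1
Reactants: 1 7-hydroxy-1-indanone
Product: 2 7-(benzyloxy)-2,3-dihydro-1H-inden-1-one
Conditions: BnBr, K2CO3, DMF, 60 °C
Reagents that add atoms: benzyl bromide, BrCc1ccccc1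
Why: Williamson ether synthesis, in which the hydrogen-bonded 7-phenol is deprotonated by carbonate and the phenoxide displaces bromide from benzyl bromide while the ketone is untouched.

Step 2
Reactants: 2 7-(benzyloxy)-2,3-dihydro-1H-inden-1-one; 3 bromobenzene
Product: 4 7-(benzyloxy)-2-phenyl-2,3-dihydro-1H-inden-1-one (racemic)
Conditions: Pd(OAc)2 (cat.), XPhos, NaOtBu, THF, 60 °C
Reagents that add atoms: none
Why: Ketone α-arylation of the Buchwald–Hartwig type, in which bromobenzene adds oxidatively to zerovalent palladium, the enolate binds and C–C reductive elimination places phenyl on C2; the more acidic product rests as its stabilised enolate, which should hold back a second arylation, and the racemic C2 centre is destroyed in step 3.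

Step 3
Reactants: 4 7-(benzyloxy)-2-phenyl-2,3-dihydro-1H-inden-1-one
Product: 5 7-(benzyloxy)-2-phenyl-1H-inden-1-one
Conditions: DDQ, 1,4-dioxane, 90 °C
Reagents that add atoms: none
Why: Quinone dehydrogenation, in which DDQ takes the benzylic C3 hydride from the readily formed enol of the 2-aryl ketone and proton loss gives the conjugated 2-phenylindenone; the benzyl aryl ether should be tolerated.

Step 4
Reactants: 6 malonyl dichloride
Product: 9 6-chloro-4-hydroxy-2H-pyran-2-one, via pyranone acid chloride 7 (not isolated), via pyranone carboxylic acid 8 (not isolated)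
Conditions: neat (2 equiv of 6 per product, moisture excluded), rt; then H2O, 1,4-dioxane, 40 °C
Reagents that add atoms: malonyl dichloride (second molecule), O=C(Cl)CC(Cl)=O; water, O
Why: Self-condensation of malonyl dichloride followed by hydrolytic decarboxylation, in which a second molecule of 6 C-acylates the methylene carbon of the first and lactonising O-acylation of the resulting enol closes acid chloride 7 with loss of two HCl, water converts 7 into the vinylogous β-keto acid 8, and gentle warming expels CO2 (which carries off the oxygen that water brought in), the 6-chloro enol-ester position being expected to outlast the brief aqueous treatment.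

Step 5
Reactants: 9 6-chloro-4-hydroxy-2H-pyran-2-one
Product: 10 4-(benzyloxy)-6-chloro-2H-pyran-2-one
Conditions: BnOH, PPh3, DIAD, THF, 0 °C to rt
Reagents that add atoms: benzyl alcohol, OCc1ccccc1
Why: Mitsunobu reaction, in which the acidic 4-hydroxyl (a vinylogous carboxylic acid) protonates the PPh3–DIAD betaine and its oxygen displaces Ph3PO from the benzyloxyphosphonium ion, so the 4-benzyl ether forms without base, without C3 alkylation and with the electrophilic 6-chloride left in place.

Step 6
Reactants: 10 4-(benzyloxy)-6-chloro-2H-pyran-2-one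
Product: 11 4-(benzyloxy)-6-(4,4,5,5-tetramethyl-1,3,2-dioxaborolan-2-yl)-2H-pyran-2-one
Conditions: B2pin2, PdCl2(dppf) (cat.), KOAc, 1,4-dioxane, 80 °C
Reagents that add atoms: bis(pinacolato)diboron, CC1(C)OB(OC1(C)C)B1OC(C)(C)C(C)(C)O1
Why: Miyaura borylation, in which zerovalent palladium inserts into the activated C6–Cl bond (a vinylogous chloroformate) and acetate-assisted transmetalation with B2pin2 followed by reductive elimination gives the alkenyl pinacol boronate, the weak base KOAc disfavouring Suzuki homocoupling.

Step 7
Reactants: 5 7-(benzyloxy)-2-phenyl-1H-inden-1-one; 11 4-(benzyloxy)-6-(4,4,5,5-tetramethyl-1,3,2-dioxaborolan-2-yl)-2H-pyran-2-one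
Product: 12 (3R)-7-(benzyloxy)-3-[4-(benzyloxy)-2-oxo-2H-pyran-6-yl]-2-phenyl-2,3-dihydro-1H-inden-1-one (mixture of C2 epimers)
Conditions: [RhCl(C2H4)2]2 (2.5 mol %), (1S,4S)-2,5-diphenylbicyclo[2.2.2]octa-2,5-diene (5.5 mol %), KOH (aq, 0.2 equiv), 1,4-dioxane/H2O, 30 °C
Reagents that add atoms: none
Why: Hayashi–Miyaura conjugate addition, in which the pyranonyl group passes from boron to the hydroxo(diene)rhodium complex (monovalent rhodium; the labile ethylene ligands of the precursor leave no achiral diene behind) and inserts into the strained, electrophilic indenone C2=C3 bond, the C2-symmetric diene exposing one enone face so that C3 is set as R; hydrolysis frees the ketone as C2 epimers that converge in step 8.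

Step 8
Reactants: 12 (3R)-7-(benzyloxy)-3-[4-(benzyloxy)-2-oxo-2H-pyran-6-yl]-2-phenyl-2,3-dihydro-1H-inden-1-one
Product: 14 (1S)-4-(benzyloxy)-1-[4-(benzyloxy)-2-oxo-2H-pyran-6-yl]-2-phenyl-3-[(trimethylsilyl)oxy]-1H-indene, via lithium enolate 13 (not isolated)
Conditions: LiN(SiMe3)2 (1.0 equiv), THF, −78 °C; Me3SiCl, −78 to 0 °C; non-aqueous work-up
Reagents that add atoms: chlorotrimethylsilane, C[Si](C)(C)Cl
Why: Enolate O-silylation, in which one equivalent of the hindered amide removes only the doubly activated C2–H (α to the ketone and benzylic) and Me3SiCl traps the enolate on oxygen; only the feebly basic HN(SiMe3)2 remains, so the indenyl-type C1–H of 14 is not ionised and the configuration of the former C3 is kept.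

Step 9
Reactants: 14 (1S)-4-(benzyloxy)-1-[4-(benzyloxy)-2-oxo-2H-pyran-6-yl]-2-phenyl-3-[(trimethylsilyl)oxy]-1H-indene; 15 diiodomethane
Product: 17 (1aS,6S,6aR)-2-(benzyloxy)-6-[4-(benzyloxy)-2-oxo-2H-pyran-6-yl]-6a-phenyl-6,6a-dihydrocyclopropa[a]inden-1a(1H)-ol, via trimethylsilyl cyclopropyl ether 16 (not isolated)
Conditions: Et2Zn, CH2I2 (carbenoid preformed), CH2Cl2, 0 °C to rt; then Bu4NF, AcOH, THF, 0 °C
Reagents that add atoms: none
Why: Simmons–Smith cyclopropanation (Furukawa variant) of the electron-rich enol ether double bond by the zinc carbenoid, expected on the face anti to the pyranonyl group (either face serves, since step 10 erases both new centres), followed by buffered fluoride cleavage of the Si–O bond near neutral pH so that the 2-phenylcyclopropanol is not opened by base.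

Step 10
Reactants: 17 (1aS,6S,6aR)-2-(benzyloxy)-6-[4-(benzyloxy)-2-oxo-2H-pyran-6-yl]-6a-phenyl-6,6a-dihydrocyclopropa[a]inden-1a(1H)-ol
Product: 19 (3S,4S)-8-(benzyloxy)-4-[4-(benzyloxy)-2-oxo-2H-pyran-6-yl]-3-hydroxy-3-phenyl-3,4-dihydronaphthalen-1(2H)-one, via C3 hydroperoxide 18 (not isolated)
Conditions: Mn(acac)2 (5 mol %), O2 (1 atm), PhH, rt; then Ar purge, PPh3, 0 °C
Reagents that add atoms: dioxygen, O=O
Why: Mn(acac)2 (divalent manganese) and O2 turn the cyclopropanol into a manganese cyclopropanolate that is oxidised by one electron, and β-scission of the oxygen-centred radical breaks the bond shared by the three- and five-membered rings (C1a–C6a, the future C1–C3 link), because this gives a tertiary benzylic radical at C3 and releases the strain of the bicyclo[3.1.0] unit, whereas scission toward the CH2 group would leave a primary radical. The closest known reaction type is the aerobic opening of cyclopropanols with Mn(acac)2 to β-peroxy ketones and their reduction to β-hydroxy ketones, together with the oxidative ring enlargement of ring-fused cyclopropanols. Ring B is not closed by a new bond but arises by ring enlargement, the one-carbon bridge C2 being taken into the former five-membered ring when the shared bond breaks, so no cyclisation mode has to compete. The new stereocentre C3 is set when O2 adds to the planar benzylic radical on the face anti to the pyranonyl group at the pre-set neighbour C4, which the peri C5–H holds pseudo-axial, giving the trans O/pyranonyl (3S,4S) arrangement with phenyl equatorial. The step needs scission of the internal bond, which the 6a-phenyl group secures, and face-selective oxygen capture, which C4 secures; both cyclopropane diastereomers give the same radical, so the cyclopropane configuration does not matter. PPh3 then reduces hydroperoxide 18 (or its bridged peroxy-hemiketal) to the alcohol under neutral conditions that spare the dehydration-prone β-hydroxy ketone.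

Step 11
Reactants: 19 (3S,4S)-8-(benzyloxy)-4-[4-(benzyloxy)-2-oxo-2H-pyran-6-yl]-3-hydroxy-3-phenyl-3,4-dihydronaphthalen-1(2H)-one
Product: 20 (3S,4S)-3,8-dihydroxy-4-(4-hydroxy-2-oxo-2H-pyran-6-yl)-3-phenyl-3,4-dihydronaphthalen-1(2H)-one
Conditions: H2 (1 atm), Pd/C (10 wt %), EtOAc, rt, stopped after uptake of two equivalents
Reagents that add atoms: none
Why: Catalytic hydrogenolysis, in which the aryl benzyl ether and the vinylogous benzyl ester of the pyranone should be cleaved in a neutral solvent faster than the pyranone ring is reduced or the tertiary C3–OH is lost; no acid or base is present to dehydrate the β-hydroxy ketone, and no stereocentre is touched.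

Compound list
1 | 7-hydroxy-1-indanone | O=C1CCc2cccc(O)c21 | starting material
2 | 7-(benzyloxy)-2,3-dihydro-1H-inden-1-one | O=C1CCc2cccc(OCc3ccccc3)c21 | intermediate
3 | bromobenzene | Brc1ccccc1 | starting material
4 | 7-(benzyloxy)-2-phenyl-2,3-dihydro-1H-inden-1-one (racemic) | O=C1C(c2ccccc2)Cc2cccc(OCc3ccccc3)c21 | intermediate
5 | 7-(benzyloxy)-2-phenyl-1H-inden-1-one | O=C1C(c2ccccc2)=Cc2cccc(OCc3ccccc3)c21 | intermediate
6 | malonyl dichloride | O=C(Cl)CC(Cl)=O | starting material
7 | 6-chloro-4-hydroxy-2-oxo-2H-pyran-3-carbonyl chloride (not isolated) | O=C(Cl)c1c(O)cc(Cl)oc1=O | intermediate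
8 | 6-chloro-4-hydroxy-2-oxo-2H-pyran-3-carboxylic acid (not isolated) | O=C(O)c1c(O)cc(Cl)oc1=O | intermediate
9 | 6-chloro-4-hydroxy-2H-pyran-2-one | O=c1cc(O)cc(Cl)o1 | intermediate
10 | 4-(benzyloxy)-6-chloro-2H-pyran-2-one | O=c1cc(OCc2ccccc2)cc(Cl)o1 | intermediate
11 | 4-(benzyloxy)-6-(4,4,5,5-tetramethyl-1,3,2-dioxaborolan-2-yl)-2H-pyran-2-one | O=c1cc(OCc2ccccc2)cc(B2OC(C)(C)C(C)(C)O2)o1 | intermediate
12 | (3R)-7-(benzyloxy)-3-[4-(benzyloxy)-2-oxo-2H-pyran-6-yl]-2-phenyl-2,3-dihydro-1H-inden-1-one (C2 epimers) | O=C1C(c2ccccc2)[C@@H](c2cc(OCc3ccccc3)cc(=O)o2)c2cccc(OCc3ccccc3)c21 | intermediate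
13 | lithium (1S)-4-(benzyloxy)-1-[4-(benzyloxy)-2-oxo-2H-pyran-6-yl]-2-phenyl-1H-inden-3-olate (not isolated) | [Li+].[O-]C1=C(c2ccccc2)[C@@H](c2cc(OCc3ccccc3)cc(=O)o2)c2cccc(OCc3ccccc3)c21 | intermediate
14 | (1S)-4-(benzyloxy)-1-[4-(benzyloxy)-2-oxo-2H-pyran-6-yl]-2-phenyl-3-[(trimethylsilyl)oxy]-1H-indene | C[Si](C)(C)OC1=C(c2ccccc2)[C@@H](c2cc(OCc3ccccc3)cc(=O)o2)c2cccc(OCc3ccccc3)c21 | intermediate
15 | diiodomethane | ICI | starting material
16 | (1aS,6S,6aR)-2-(benzyloxy)-6-[4-(benzyloxy)-2-oxo-2H-pyran-6-yl]-6a-phenyl-1a-[(trimethylsilyl)oxy]-1,1a,6,6a-tetrahydrocyclopropa[a]indene (not isolated; cyclopropane anti to the pyranonyl group) | C[Si](C)(C)O[C@@]12C[C@]1(c1ccccc1)[C@@H](c1cc(OCc3ccccc3)cc(=O)o1)c1cccc(OCc3ccccc3)c12 | intermediate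
17 | (1aS,6S,6aR)-2-(benzyloxy)-6-[4-(benzyloxy)-2-oxo-2H-pyran-6-yl]-6a-phenyl-6,6a-dihydrocyclopropa[a]inden-1a(1H)-ol (cyclopropane anti to the pyranonyl group) | O[C@@]12C[C@]1(c1ccccc1)[C@@H](c1cc(OCc3ccccc3)cc(=O)o1)c1cccc(OCc3ccccc3)c12 | intermediate
18 | (3S,4R)-8-(benzyloxy)-4-[4-(benzyloxy)-2-oxo-2H-pyran-6-yl]-3-hydroperoxy-3-phenyl-3,4-dihydronaphthalen-1(2H)-one (not isolated) | O=C1C[C@@](OO)(c2ccccc2)[C@@H](c2cc(OCc3ccccc3)cc(=O)o2)c2cccc(OCc3ccccc3)c21 | intermediate
19 | (3S,4S)-8-(benzyloxy)-4-[4-(benzyloxy)-2-oxo-2H-pyran-6-yl]-3-hydroxy-3-phenyl-3,4-dihydronaphthalen-1(2H)-one | O=C1C[C@@](O)(c2ccccc2)[C@@H](c2cc(OCc3ccccc3)cc(=O)o2)c2cccc(OCc3ccccc3)c21 | intermediate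
20 | (3S,4S)-3,8-dihydroxy-4-(4-hydroxy-2-oxo-2H-pyran-6-yl)-3-phenyl-3,4-dihydronaphthalen-1(2H)-one | O=C1C[C@@](O)(c2ccccc2)[C@@H](c2cc(O)cc(=O)o2)c2cccc(O)c21 | target

Total step count: 11 steps.
Longest linear sequence: 8 steps (steps 1, 2, 3, 7, 8, 9, 10 and 11 from compound 1; the pyranone branch, steps 4 to 6 and then 7 to 11, is equally long).

Steps most likely to fail

Step 7. The electron-poor, α-oxygenated alkenyl boronate may lose boron by protonolysis before it transmetalates, the α-phenyl-substituted enone may insert slowly, or the face selectivity may be low. The fallback reverses the polarity of the C3–pyranonyl bond formation. It sets out from indenone 5: enantioselective conjugate borylation (CuCl, chiral bisphosphine such as (R)-DTBM-SEGPHOS, NaOtBu cat., B2pin2, MeOH, THF, rt) should give the β-boryl ketone (3R)-7-(benzyloxy)-2-phenyl-3-(4,4,5,5-tetramethyl-1,3,2-dioxaborolan-2-yl)-2,3-dihydro-1H-inden-1-one F1. Stereoretentive Suzuki–Miyaura coupling of this secondary benzylic boronate with chloropyranone 10 (Pd2(dba)3, PPh3, Ag2O, DME, 70 °C) comes back to the route at 12. Step 6 is then not needed; should the coupling invert C3, the antipodal bisphosphine is used in the borylation.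

Step 10. The small O2 molecule may capture the planar C3 radical with poor facial selectivity, the pyranonyl group may migrate to the radical centre if O2 is deficient, or the tertiary carbinol may dehydrate to a naphthol during peroxide reduction. The fallback traps the same radical with a bulky persistent radical instead of O2. It sets out from cyclopropanol 17: oxidative opening with stoichiometric Mn(acac)3 (trivalent manganese) and TEMPO in MeCN at rt under argon should give the alkoxyamine (3S,4R)-8-(benzyloxy)-4-[4-(benzyloxy)-2-oxo-2H-pyran-6-yl]-3-phenyl-3-[(2,2,6,6-tetramethylpiperidin-1-yl)oxy]-3,4-dihydronaphthalen-1(2H)-one F2. C–O bond formation at a tertiary benzylic carbon is reversible, so the adduct can settle as the trans isomer. Cleavage of the N–O bond with Zn dust in AcOH/THF at rt comes back to the route at 19.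

Step 9. The indenyl-type C1–H of 14 may be ionised (loss of configuration at the future C4), carbenoid transfer to the tetrasubstituted double bond may be slow, or zinc iodide may rearrange siloxycyclopropane 16. The fallback cyclopropanates the enolate directly. It sets out from ketone 12: the lithium enolate 13, made as in step 8, is not silylated but treated at −78 °C to rt in THF with the samarium carbenoid generated from Sm metal and diiodomethane 15; aqueous NH4Cl then gives the cyclopropanol and the route is rejoined at 17. The neutral silyl indene, the zinc Lewis acid and the fluoride treatment are all avoided.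

Further compounds
F1 | step 7 | (3R)-7-(benzyloxy)-2-phenyl-3-(4,4,5,5-tetramethyl-1,3,2-dioxaborolan-2-yl)-2,3-dihydro-1H-inden-1-one (C2 epimers) | O=C1C(c2ccccc2)[C@@H](B2OC(C)(C)C(C)(C)O2)c2cccc(OCc3ccccc3)c21
F2 | step 10 | (3S,4R)-8-(benzyloxy)-4-[4-(benzyloxy)-2-oxo-2H-pyran-6-yl]-3-phenyl-3-[(2,2,6,6-tetramethylpiperidin-1-yl)oxy]-3,4-dihydronaphthalen-1(2H)-one | O=C1C[C@@](ON2C(C)(C)CCCC2(C)C)(c2ccccc2)[C@@H](c2cc(OCc3ccccc3)cc(=O)o2)c2cccc(OCc3ccccc3)c21
F0 | step 9 | none | none
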